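## Retrosynthetic overview

1. Schizolaenone C ⇒ a 6-iodo, tris-O-silylated (2S)-flavanone + geranyl acetate. The C6–C1'' aryl–geranyl bond is made last by a visible-light photoredox/nickel reductive coupling, and the silyl ethers are cleaved in the same flask.
2. The iodide ⇒ iodination ortho to the free, chelated 5-OH of the 7,3',5'-tris-silyl ether ⇒ (2S)-5,7,3',5'-tetrahydroxyflavanone.
3. The tetrol ⇒ (2S)-pinocembrin by sterically controlled iridium C–H borylation/oxidation at C3' and C5' of ring B.
4. No ring is constructed. Rings A, C and B and the C2 stereocentre are bought together in (2S)-pinocembrin and only decorated, in the order ring B oxygenation, ring A iodination, ring A geranylation.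

Assumption: natural (2S)-(−)-pinocembrin is bought as the single enantiomer (ee checked by chiral HPLC before use).

## Route

Step 1
Reactants: 1 (2S)-pinocembrin [(2S)-5,7-dihydroxy-2-phenylchroman-4-one]; 2 pinacolborane; 3 bis(pinacolato)diboron; 4 N-methylmorpholine N-oxide
Product: 7 (2S)-5,7,3',5'-tetrahydroxyflavanone [(2S)-2-(3,5-dihydroxyphenyl)-5,7-dihydroxychroman-4-one], via tetraborylated flavanone 5 (not isolated), via tetrakis(boryloxy) flavanone 6 (not isolated)
Conditions: HBpin (2.2 equiv), THF, rt→60 °C; [Ir(OMe)(cod)]2 (3 mol%), dtbpy (6 mol%), B2pin2 (2.5 equiv), THF, 80 °C, 16 h; then NMO (6 equiv), THF, 50 °C; aq. NH4Cl; SiO2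
Reagents that add atoms: N-methylmorpholine N-oxide, C[N+]1([O-])CCOCC1 (the two new phenolic O atoms of 7); pinacolborane, CC1(C)OBOC1(C)C, and bis(pinacolato)diboron, CC1(C)OB(OC1(C)C)B1OC(C)(C)C(C)(C)O1 (boryl groups of 5 and 6, lost on hydrolysis)
Why: In-situ O-borylation masks both phenols, and sterically governed iridium-catalysed aromatic C–H borylation can then attack only C3', C4' and C5' of ring B (both ring A C–H bonds lie between two oxygens, the ring B ortho positions next to the C2 branch); exhaustive borylation turns the meta-monoboronate into the 3',5'-bis(boronate) while the para-monoboronate cannot react further (about 2:1 expected, the 4'-hydroxy by-product naringenin being removed by chromatography), and neutral N-oxide oxidation of the C–B bonds with hydrolysis gives 7 with the bought S configuration at C2 untouched, since no base or acid is present.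

Step 2
Reactants: 7 (2S)-5,7,3',5'-tetrahydroxyflavanone; 8 tert-butyldimethylsilyl chloride
Product: 9 (2S)-7,3',5'-tris(tert-butyldimethylsilyloxy)-5-hydroxyflavanone
Conditions: TBSCl (3.3 equiv), imidazole (6 equiv), DMF, 0 °C→rt
Reagents that add atoms: tert-butyldimethylsilyl chloride, CC(C)(C)[Si](C)(C)Cl
Why: Chemoselective O-silylation, in which the 7-, 3'- and 5'-OH react fast while the 5-OH stays free because it is held in a hydrogen bond to the C4 carbonyl, and imidazole is too weak a base to open the pyranone ring, so C2 is not epimerised.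

Step 3
Reactants: 9 (2S)-7,3',5'-tris(tert-butyldimethylsilyloxy)-5-hydroxyflavanone; 10 N-iodosuccinimide
Product: 11 (2S)-6-iodo-7,3',5'-tris(tert-butyldimethylsilyloxy)-5-hydroxyflavanone
Conditions: NIS (1.05 equiv), DMF, 0 °C, dark, 1 h
Reagents that add atoms: N-iodosuccinimide, O=C1CCC(=O)N1I
Why: Electrophilic aromatic iodination directed by the only free phenol, where acid-free NIS attacks the position ortho to the 5-OH (C6), the regiochemistry established for 5-hydroxy-7-alkoxyflavonoids, while C8 and the silylated ring B stay untouched; no stereocentre is involved.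

Step 4
Reactants: 11 (2S)-6-iodo-7,3',5'-tris(tert-butyldimethylsilyloxy)-5-hydroxyflavanone; 12 geranyl acetate [(2E)-3,7-dimethylocta-2,6-dien-1-yl acetate]
Product: 14 Schizolaenone C [(2S)-2-(3,5-dihydroxyphenyl)-6-[(2E)-3,7-dimethylocta-2,6-dien-1-yl]-5,7-dihydroxychroman-4-one], via 6-geranyl tris-silyl ether 13 (not isolated)
Conditions: 12 (2 equiv), NiBr2·MeOCH2CH2OMe (10 mol%), dtbpy (12 mol%), 4CzIPN (2 mol%), Hantzsch ester (1.5 equiv), NaHCO3 (2.5 equiv), dry degassed DMA, 450 nm LEDs, 25 °C, 12 h; then MeOH, KHF2 (8 equiv), rt, 3 h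
Reagents that add atoms: geranyl acetate, CC(C)=CCC/C(C)=C/COC(C)=O
Why: Proposed new method: a visible-light photoredox/nickel reductive cross-electrophile coupling of a di-ortho-oxygenated aryl iodide bearing a free chelated ortho-phenol with a terpenyl allylic acetate, in which excited 4CzIPN is quenched by the Hantzsch ester and its radical anion reduces the dtbpy-ligated divalent nickel bromide to zerovalent nickel, which inserts into the weak C6–I bond and ionises geranyl acetate to an η3-geranylnickel species, a further photochemical electron transfer (or aryl/allyl exchange between two divalent nickel centres) brings both fragments onto one nickel, and C–C reductive elimination at the unsubstituted allyl terminus gives the linear product with the E geometry kept (syn/anti exchange would need a tertiary η1-allyl), the site being fixed by the iodide and C2 untouched under near-neutral conditions at a wavelength the flavanone does not absorb; the closest known reaction types are nickel-catalysed reductive couplings of aryl halides with allylic acetates driven by zinc or a cathode and photoredox/nickel cross-electrophile couplings of aryl halides with alkyl halides; KHF2 in MeOH then cleaves the three phenolic silyl ethers by fluoride-mediated Si–O cleavage.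

## Compound list

1 | (2S)-pinocembrin, (2S)-5,7-dihydroxy-2-phenylchroman-4-one | O=C1C[C@@H](c2ccccc2)Oc2cc(O)cc(O)c12 | starting material
2 | pinacolborane | CC1(C)OBOC1(C)C | starting material
3 | bis(pinacolato)diboron | CC1(C)OB(OC1(C)C)B1OC(C)(C)C(C)(C)O1 | starting material
4 | N-methylmorpholine N-oxide | C[N+]1([O-])CCOCC1 | starting material
5 | (2S)-5,7-bis(pinacolboryloxy)-2-[3,5-bis(pinacolboryl)phenyl]chroman-4-one (not isolated) | O=C1C[C@@H](c2cc(B3OC(C)(C)C(C)(C)O3)cc(B3OC(C)(C)C(C)(C)O3)c2)Oc2cc(OB3OC(C)(C)C(C)(C)O3)cc(OB3OC(C)(C)C(C)(C)O3)c12 | intermediate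
6 | (2S)-5,7-bis(pinacolboryloxy)-2-[3,5-bis(pinacolboryloxy)phenyl]chroman-4-one (not isolated) | O=C1C[C@@H](c2cc(OB3OC(C)(C)C(C)(C)O3)cc(OB3OC(C)(C)C(C)(C)O3)c2)Oc2cc(OB3OC(C)(C)C(C)(C)O3)cc(OB3OC(C)(C)C(C)(C)O3)c12 | intermediate
7 | (2S)-5,7,3',5'-tetrahydroxyflavanone | O=C1C[C@@H](c2cc(O)cc(O)c2)Oc2cc(O)cc(O)c12 | intermediate
8 | tert-butyldimethylsilyl chloride | CC(C)(C)[Si](C)(C)Cl | starting material
9 | (2S)-7,3',5'-tris(tert-butyldimethylsilyloxy)-5-hydroxyflavanone | O=C1C[C@@H](c2cc(O[Si](C)(C)C(C)(C)C)cc(O[Si](C)(C)C(C)(C)C)c2)Oc2cc(O[Si](C)(C)C(C)(C)C)cc(O)c12 | intermediate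
10 | N-iodosuccinimide | O=C1CCC(=O)N1I | starting material
11 | (2S)-6-iodo-7,3',5'-tris(tert-butyldimethylsilyloxy)-5-hydroxyflavanone | O=C1C[C@@H](c2cc(O[Si](C)(C)C(C)(C)C)cc(O[Si](C)(C)C(C)(C)C)c2)Oc2cc(O[Si](C)(C)C(C)(C)C)c(I)c(O)c12 | intermediate
12 | geranyl acetate, (2E)-3,7-dimethylocta-2,6-dien-1-yl acetate | CC(C)=CCC/C(C)=C/COC(C)=O | starting material
13 | (2S)-6-[(2E)-3,7-dimethylocta-2,6-dien-1-yl]-7,3',5'-tris(tert-butyldimethylsilyloxy)-5-hydroxyflavanone (not isolated) | CC(C)=CCC/C(C)=C/Cc1c(O[Si](C)(C)C(C)(C)C)cc2c(c1O)C(=O)C[C@@H](c1cc(O[Si](C)(C)C(C)(C)C)cc(O[Si](C)(C)C(C)(C)C)c1)O2 | intermediate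
14 | Schizolaenone C, (2S)-6-geranyl-5,7,3',5'-tetrahydroxyflavanone | CC(C)=CCC/C(C)=C/Cc1c(O)cc2c(c1O)C(=O)C[C@@H](c1cc(O)cc(O)c1)O2 | target

## Step count and risks

Total step count: 4. Longest linear sequence: 4 steps (1 → 7 → 9 → 11 → 14).

**Step 4 (proposed new coupling).** Likely failure modes are protodeiodination back to 9, slow turnover at the doubly ortho-substituted C6, partial loss of the 7-O-silyl group followed by O-geranylation, and E/Z erosion. The fallback is a Stille coupling (known chemistry). It sets out from 11 and comes back at 13. Geranyl chloride and Bu3SnLi give tributyl[(2E)-3,7-dimethylocta-2,6-dien-1-yl]stannane F1. F1 is coupled with 11 using Pd(PPh3)4 (5 mol%) in DMF at 80 °C, neutral conditions precedented for prenylstannanes and iodoflavonoids. This gives 13, now isolated, which is desilylated with KHF2/MeOH to 14.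

**Step 1 (ring B C–H borylation/oxidation).** The yield has a statistical ceiling of about 2:1 in favour of the 3',5'-product. Other risks are incomplete second borylation, slowing of the catalyst by the chelating 5-O-boryl ketone, and difficult separation of the very polar 7 from naringenin. The fallback moves the hydroxylation to the end, onto a lipophilic substrate with a single free phenol. It sets out from 1 and comes back at 14.
- 1 is monosilylated (TBSCl 1.1 equiv, imidazole, DMF) to (2S)-7-(tert-butyldimethylsilyloxy)-5-hydroxyflavanone F2.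
- F2 is iodinated with NIS to (2S)-6-iodo-7-(tert-butyldimethylsilyloxy)-5-hydroxyflavanone F3.
- F3 is geranylated with 12 by the step 4 protocol without fluoride (or by the Stille alternative) to (2S)-6-geranyl-7-(tert-butyldimethylsilyloxy)-5-hydroxyflavanone F4.
- F4 is borylated ([Ir(OMe)(cod)]2, dtbpy, B2pin2, THF, 80 °C) to (2S)-6-geranyl-7-(tert-butyldimethylsilyloxy)-5-hydroxy-3',5'-bis(pinacolboryl)flavanone F5, which is purified on silica from the 4'-monoboronate.
- NMO oxidation of F5 gives (2S)-6-geranyl-7-(tert-butyldimethylsilyloxy)-5,3',5'-trihydroxyflavanone F6, which is desilylated in the same flask with KHF2/MeOH to 14.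

**Step 3 (iodination).** Possible failures are attack at C8, iodination of the silylated ring B, or di-iodination. The fallback replaces halogenation/cross-coupling by an O-to-C transfer from the 5-oxygen. It sets out from 9 and comes back at 13. A Mitsunobu reaction of the 5-OH of 9 with geraniol (PPh3, DIAD, THF, 0 °C→rt) gives (2S)-5-[(2E)-3,7-dimethylocta-2,6-dien-1-yloxy]-7,3',5'-tris(tert-butyldimethylsilyloxy)flavanone F7. Montmorillonite K10 in CH2Cl2 at 0 °C then induces the known clay-mediated ortho [1,3] shift of the allylic group to C6, the only free ortho position of O5. This gives 13, which is desilylated with KHF2/MeOH to 14.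

Further compounds
F1 | step 4 | tributyl[(2E)-3,7-dimethylocta-2,6-dien-1-yl]stannane | CC(C)=CCC/C(C)=C/C[Sn](CCCC)(CCCC)CCCC
F2 | step 1 | (2S)-7-(tert-butyldimethylsilyloxy)-5-hydroxyflavanone | O=C1C[C@@H](c2ccccc2)Oc2cc(O[Si](C)(C)C(C)(C)C)cc(O)c12
F3 | step 1 | (2S)-6-iodo-7-(tert-butyldimethylsilyloxy)-5-hydroxyflavanone | O=C1C[C@@H](c2ccccc2)Oc2cc(O[Si](C)(C)C(C)(C)C)c(I)c(O)c12
F4 | step 1 | (2S)-6-[(2E)-3,7-dimethylocta-2,6-dien-1-yl]-7-(tert-butyldimethylsilyloxy)-5-hydroxyflavanone | CC(C)=CCC/C(C)=C/Cc1c(O[Si](C)(C)C(C)(C)C)cc2c(c1O)C(=O)C[C@@H](c1ccccc1)O2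
F5 | step 1 | (2S)-6-[(2E)-3,7-dimethylocta-2,6-dien-1-yl]-7-(tert-butyldimethylsilyloxy)-5-hydroxy-3',5'-bis(pinacolboryl)flavanone | CC(C)=CCC/C(C)=C/Cc1c(O[Si](C)(C)C(C)(C)C)cc2c(c1O)C(=O)C[C@@H](c1cc(B3OC(C)(C)C(C)(C)O3)cc(B3OC(C)(C)C(C)(C)O3)c1)O2
F6 | step 1 | (2S)-6-[(2E)-3,7-dimethylocta-2,6-dien-1-yl]-7-(tert-butyldimethylsilyloxy)-5,3',5'-trihydroxyflavanone | CC(C)=CCC/C(C)=C/Cc1c(O[Si](C)(C)C(C)(C)C)cc2c(c1O)C(=O)C[C@@H](c1cc(O)cc(O)c1)O2
F7 | step 3 | (2S)-5-[(2E)-3,7-dimethylocta-2,6-dien-1-yloxy]-7,3',5'-tris(tert-butyldimethylsilyloxy)flavanone | CC(C)=CCC/C(C)=C/COc1cc(O[Si](C)(C)C(C)(C)C)cc2c1C(=O)C[C@@H](c1cc(O[Si](C)(C)C(C)(C)C)cc(O[Si](C)(C)C(C)(C)C)c1)O2
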